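## Retrosynthetic overview

- Last bond made: the aryl–furan C–C bond, by C–H borylation of the free, unhindered α-position of the furan and Suzuki coupling with unprotected bromohydroquinone, so the phenols never need protection.
- Key disconnection: the ester C–O bond at the carbinol stereocentre. The (S)-senecioate is made directly from the racemic furyl carbinol by a dynamic kinetic, enantioselective O-acylation that installs the acyl group and the only stereocentre in one operation.
- Racemic carbinol: from furan-3-carbaldehyde and prenyl bromide by linear (α-selective) prenylation.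
- Rings: none is built. The furan comes from furan-3-carbaldehyde and the benzene ring from bromohydroquinone.

Assumption: the senecioyl carbonate used as acyl donor is not a catalogue compound, so its one-step preparation is counted as a step (side branch).

## Route

Step 1
Reactants: 1 furan-3-carbaldehyde; 2 1-bromo-3-methylbut-2-ene (prenyl bromide)
Product: 5 (±)-1-(furan-3-yl)-4-methylpent-3-en-1-ol, via prenylzinc bromide 3 (not isolated), via reverse-prenyl zinc alkoxide 4 (not isolated)
Conditions: Zn dust, HMPA, 130 °C; then aq NH4Cl
Reagents that add atoms: zinc, [Zn] (present only in intermediates 3 and 4, not in 5)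
Why: Barbier reaction under thermodynamic control: zinc inserts into 2 to give 3, which adds kinetically through its γ-carbon to give the hindered alkoxide 4, and at 130 °C in HMPA this adduct reverts (retro-allylation) and funnels to the linear α-adduct; the stereocentre is deliberately formed racemic because step 3 is stereoconvergent.

Step 2
Reactants: 6 3-methylbut-2-enoic acid (senecioic acid)
Product: 7 3-methylbut-2-enoyl propan-2-yl carbonate
Conditions: i-PrOCOCl, Et3N, Et2O, 0 °C; filter under argon, concentrate, use at once
Reagents that add atoms: isopropyl chloroformate, CC(C)OC(=O)Cl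
Why: Mixed carboxylic–carbonic anhydride formation: the triethylammonium carboxylate of 6 is O-acylated by the chloroformate at 0 °C, and the branched isopropyl group slows disproportionation enough for the carbonate to be filtered free of ammonium salt and used directly.

Step 3
Reactants: 5 (±)-1-(furan-3-yl)-4-methylpent-3-en-1-ol; 7 3-methylbut-2-enoyl propan-2-yl carbonate
Product: 8 (S)-1-(furan-3-yl)-4-methylpent-3-en-1-yl 3-methylbut-2-enoate
Conditions: (S)-BTM [(S)-benzotetramisole] (5 mol %), (η5-C5Ph5)Ru(CO)2Cl (4 mol %), KOtBu (5 mol %), 7 (1.5 equiv, added over 10 h), toluene, 25 °C, argon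
Reagents that add atoms: none
Why: Proposed new method: a dynamic kinetic resolution by enantioselective acyl transfer in which the chiral isothiourea is N-acylated by carbonate 7 to a senecioyl isothiouronium ion (the isopropyl carbonate leaving group collapses to CO2 and isopropoxide, which acts as the general base and leaves no carboxylate to bind ruthenium), the furan ring of the (S)-carbinol stacks on the cationic benzothiazolium face (cation–π) so that (S)-5 is acylated much faster than (R)-5 [the mirror image of the known preference of (R)-BTM for (R)-1-arylalkanols, with the same CIP order O > (hetero)aryl > CH2], and the ruthenium alkoxide continuously racemises the slow (R)-carbinol by reversible β-hydride elimination and re-addition while the ester is configurationally inert, so all material converges on (S)-8; the closest known reactions are the ruthenium/planar-chiral DMAP dynamic kinetic resolution of secondary alcohols with acetyl isopropyl carbonate, the isothiourea-catalysed kinetic resolution of aryl carbinols with anhydrides and the ruthenium/lipase dynamic kinetic resolution of homoallylic alcohols, and what is new is the isothiourea/ruthenium pairing, the α,β-unsaturated acyl carbonate donor and the furan-3-yl homoallylic substrate.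

Step 4
Reactants: 8 (S)-1-(furan-3-yl)-4-methylpent-3-en-1-yl 3-methylbut-2-enoate; 9 2-bromobenzene-1,4-diol (bromohydroquinone)
Product: 11 (S)-1-[5-(2,5-dihydroxyphenyl)furan-3-yl]-4-methylpent-3-en-1-yl 3-methylbut-2-enoate (the target), via furan-5-yl pinacol boronate 10 (not isolated)
Conditions: [Ir(OMe)(cod)]2 (1.5 mol %), 4,4'-di-tert-butyl-2,2'-bipyridine (3 mol %), B2pin2 (0.55 equiv), THF, 40 °C; then 9, Pd(OAc)2 (3 mol %), SPhos (6 mol %), degassed aq K3PO4, 40 °C; work-up under argon with dilute aq NH4Cl
Reagents that add atoms: bis(pinacolato)diboron, CC1(C)OB(OC1(C)C)B1OC(C)(C)C(C)(C)O1 (its boryl group is carried only in intermediate 10 and is lost again in the coupling)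
Why: One-pot iridium-catalysed C–H borylation/Suzuki–Miyaura coupling: borylation is sterically controlled and takes the only unhindered α-C–H of the 3-substituted furan (C5, remote from the branched side chain), and boronate 10 then couples with 9 at 40 °C under phosphate conditions mild enough for the free hydroquinone, the senecioate and the stereocentre, which is not touched.

## Compound list

1 | furan-3-carbaldehyde | O=Cc1ccoc1 | starting material
2 | 1-bromo-3-methylbut-2-ene (prenyl bromide) | CC(C)=CCBr | starting material
3 | (3-methylbut-2-en-1-yl)zinc bromide (prenylzinc bromide; not isolated) | CC(C)=CC[Zn]Br | intermediate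
4 | bromozinc (±)-1-(furan-3-yl)-2,2-dimethylbut-3-en-1-olate (reverse-prenyl γ-adduct; not isolated) | C=CC(C)(C)C(O[Zn]Br)c1ccoc1 | intermediate
5 | (±)-1-(furan-3-yl)-4-methylpent-3-en-1-ol | CC(C)=CCC(O)c1ccoc1 | intermediate
6 | 3-methylbut-2-enoic acid (senecioic acid) | CC(C)=CC(=O)O | starting material
7 | 3-methylbut-2-enoyl propan-2-yl carbonate | CC(C)=CC(=O)OC(=O)OC(C)C | intermediate
8 | (S)-1-(furan-3-yl)-4-methylpent-3-en-1-yl 3-methylbut-2-enoate | CC(C)=CC[C@H](OC(=O)C=C(C)C)c1ccoc1 | intermediate
9 | 2-bromobenzene-1,4-diol (bromohydroquinone) | Oc1ccc(O)c(Br)c1 | starting material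
10 | (S)-4-methyl-1-[5-(4,4,5,5-tetramethyl-1,3,2-dioxaborolan-2-yl)furan-3-yl]pent-3-en-1-yl 3-methylbut-2-enoate (not isolated) | CC(C)=CC[C@H](OC(=O)C=C(C)C)c1coc(B2OC(C)(C)C(C)(C)O2)c1 | intermediate
11 | (S)-1-[5-(2,5-dihydroxyphenyl)furan-3-yl]-4-methylpent-3-en-1-yl 3-methylbut-2-enoate | CC(C)=CC[C@H](OC(=O)C=C(C)C)c1coc(-c2cc(O)ccc2O)c1 | target

## Summary

Total step count: 4 (steps 1–4).
Longest linear sequence: 3 steps (1 → 3 → 4) from furan-3-carbaldehyde; step 2 is a one-step side branch.

## Steps most likely to fail, with fallbacks

**Step 3 (the proposed new dynamic kinetic acylation).** Risks are a moderate selectivity factor for the small furan-3-yl group, mutual inhibition of the isothiourea and the ruthenium catalyst, attack at the carbonate carbonyl of 7, and partial deconjugation of the senecioyl group. The fallback uses known chemistry only, sets out from 5 and comes back at 8. Dess–Martin periodinane (NaHCO3-buffered, CH2Cl2, 0 °C) oxidises 5 to the β,γ-unsaturated ketone 1-(furan-3-yl)-4-methylpent-3-en-1-one F1. Reduction with (−)-DIP-Cl (THF, −25 °C, diethanolamine work-up) is non-basic, so the alkene does not move into conjugation, and gives (S)-1-(furan-3-yl)-4-methylpent-3-en-1-ol F2, in the same sense as acetophenone giving (S)-1-phenylethanol. Steglich esterification of this alcohol with acid 6 (DCC, catalytic DMAP, CH2Cl2, 0 °C) then gives 8 with retention.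

**Step 4 (one-pot borylation/Suzuki with the free hydroquinone).** Risks are oxidation of the hydroquinone to the quinone under base, slow oxidative addition into the electron-rich phenoxide, and protodeboronation of the furyl boronate. The fallback switches to a protected coupling partner and a stepwise sequence; it sets out from 8 and 9 and comes back at 11. Bromohydroquinone 9 is silylated (TBSCl, imidazole, DMF) to 2-bromo-1,4-bis(tert-butyldimethylsilyloxy)benzene F3. Ester 8 is borylated as in step 4 and boronate 10 is isolated by filtration through a short silica plug. Suzuki coupling of 10 with this bromide (Pd(OAc)2, SPhos, K3PO4, THF/H2O, 50 °C) gives (S)-1-{5-[2,5-bis(tert-butyldimethylsilyloxy)phenyl]furan-3-yl}-4-methylpent-3-en-1-yl 3-methylbut-2-enoate F4. HF·pyridine (THF/pyridine, 0 °C) removes both aryl silyl ethers without touching the senecioate and gives 11.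

**Step 1 (α-selective prenylation).** Risks are incomplete γ-to-α equilibration, which leaves reverse-prenyl alcohol, and decomposition of the furan aldehyde at 130 °C. The fallback builds the prenyl group in two stages; it sets out from 1 and comes back at 5. Allylmagnesium bromide (THF, −78 °C) adds to 1 to give (±)-1-(furan-3-yl)but-3-en-1-ol F5. Cross-metathesis of this alcohol with excess 2-methylbut-2-ene, using the second-generation Grubbs catalyst (H2IMes)(PCy3)Cl2Ru=CHPh in CH2Cl2 at 40 °C, gives 5.

## Further compounds

F1 | step 3 | 1-(furan-3-yl)-4-methylpent-3-en-1-one | CC(C)=CCC(=O)c1ccoc1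
F2 | step 3 | (S)-1-(furan-3-yl)-4-methylpent-3-en-1-ol | CC(C)=CC[C@H](O)c1ccoc1
F3 | step 4 | 2-bromo-1,4-bis(tert-butyldimethylsilyloxy)benzene | CC(C)(C)[Si](C)(C)Oc1ccc(O[Si](C)(C)C(C)(C)C)c(Br)c1
F4 | step 4 | (S)-1-{5-[2,5-bis(tert-butyldimethylsilyloxy)phenyl]furan-3-yl}-4-methylpent-3-en-1-yl 3-methylbut-2-enoate | CC(C)=CC[C@H](OC(=O)C=C(C)C)c1coc(-c2cc(O[Si](C)(C)C(C)(C)C)ccc2O[Si](C)(C)C(C)(C)C)c1
F5 | step 1 | (±)-1-(furan-3-yl)but-3-en-1-ol | C=CCC(O)c1ccoc1
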